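A reading at 5.0 min lies 1.00 min beyond the last teal reading, so the question is how far a nearly straight curve runs on.

| setting | teal | red | west | north-west | east |
|---|---|---|---|---|---|
| electrophile | 0.50 mM | 0.50 mM | 0.50 mM | 0.50 mM | 0.50 mM |
| free base | 0.57 mM | 2.8 mM | 0.500 mM | 1.00 mM | 2.00 mM |
| solid nucleophile | 0.65 mM | 0.65 mM | 0.650 mM | 0.650 mM | 0.650 mM |
| remark | run made earlier | run made earlier |  |  |  |
| time |  |  | 5.0 min | 5.0 min | 5.0 min |

| run | time / min | electrophile / % | target / % |
|---|---|---|---|
| teal | 0.500 | 98.4 | 2.9 |
| teal | 1.00 | 93.3 | 5.9 |
| teal | 1.50 | 88.9 | 14.8 |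
| teal | 2.00 | 81.7 | 19.1 |
| teal | 2.50 | 76.7 | 25.5 |
| teal | 3.00 | 69.1 | 29.4 |
| teal | 4.00 | 57.8 | 40.5 |
| red | 0.200 | 99.4 | 1.2 |
| red | 0.500 | 97.8 | 1.4 |
| red | 1.00 | 92.3 | 6.0 |
| red | 1.50 | 88.7 | 11.5 |
| red | 2.00 | 82.0 | 18.5 |
| red | 3.00 | 67.1 | 28.3 |
| red | 4.00 | 57.8 | 42.6 |

(scatter of a reading: 1 percentage point)

1. part of the electrophile that has reacted at the end, west
2. part of the electrophile that has reacted at the end, north-west
3. part of the electrophile that has reacted at the end, east
4. what raising the concentration of free base from its lowest to its highest value here does to the part of the electrophile that has reacted (changes below 5 percentage points count as none) (it rises / no change / it falls)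

- given per volume of solution although it is solid: solid nucleophile
- on the list of suspects stand: electrophile + nucleophile <-> acid set free + target; nucleophile + acid set free <-> protonated nucleophile; acid set free + free base <-> salt of the base; solid nucleophile <-> nucleophile; nucleophile <-> dormant form
- at the start none of the solid nucleophile is in solution

After a short lag, the electrophile in teal falls at 0.0580 mM min⁻¹ between 0.500 min and 4.00 min. This feed rate v, the electrophile consumed per minute on the straight part, matches the 0.0571 mM min⁻¹ of red, although red holds 4.91 times the free base.

My own bracket for the reacted part at 5.0 min starts from teal's last reading, 42.2%. From below, letting the rate fall in step with the electrophile left gives 52.7%. From above, holding v unchanged gives 53.8%. Each edge carries the scatter of 1 percentage point. Acid set free matches reacted electrophile one to one, so the total released, salt of the base counted, reaches about 0.269 mM, less than the 0.500 mM of free base in west. The same bracket therefore serves all three flasks.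

The forecast gives 53.5%, 54% and 54%, hence no change, holding that “The rate is therefore effectively zero order in base”. Its west value lies inside the bracket; the other two lie 0.2 points above the upper edge, well within the scatter.

The flasks give 52.7%, 52.7% and 52.7%, so no change: a shift of 0.0072 points, with west at the lower edge. West still holds 47% of its free base at 5.00 min, beside 1.73 × 10⁻⁴ mM of protonated nucleophile.

    electrophile + nucleophile ⇌ acid set free + target (K = 0.767, k = 28.7 M⁻¹ s⁻¹)
    nucleophile + acid set free ⇌ protonated nucleophile, settled at all times (K = 1.30 × 10⁵ M⁻¹)
    acid set free + free base ⇌ salt of the base, settled at all times (K = 1.00 × 10⁸ M⁻¹)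
    solid nucleophile ⇌ nucleophile, rate k4*(cs4 - [nucleophile]) while solid is left; crystals form when [nucleophile] > cs4 (solubility = 0.200 mM, k = 0.0125 s⁻¹)
    nucleophile ⇌ dormant form (K = 0.339, k = 0.285 s⁻¹)

A neighbour of east gets 0.26 mM of solid nucleophile, now the limiting reagent. At v, consuming that charge takes 4.48 min, less than the reading time, and one nucleophile per electrophile caps the reacted part at 52.0%. The neighbour gives 42.3%, below that cap, with solid at 0%. Nucleophile, dormant form and protonated nucleophile together hold 0.0485 mM, which leaves 42.3% of the electrophile charged as target.

(The data were computed from invented constants.)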